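**Retrosynthetic overview**
1. Both esters go on last (C6 4-hydroxybenzoate, then C10 angelate) onto a bicyclic enone diol; the C10 carbinol is set by Luche reduction.
2. The seven-membered ring is closed second, by ring-closing metathesis at C8=C9 of a trans-1,2-disubstituted cyclopentane.
3. The five-membered ring is closed first, by rhodium-catalysed hydroacylation (C3–C4) of a 4-pentenal, followed by isopropyl addition to the C4 ketone.
4. Key disconnection C1–C5: dianionic Ireland–Claisen [3,3] rearrangement of an allyl β-hydroxy ester; the bought C6 carbinol fixes C5 and the quaternary C1.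
5. Fragments: β-hydroxy ester 3 from ethyl (3R)-4-chloro-3-hydroxybutanoate; allylic alcohol 6 from (E)-4-acetoxy-2-methylbut-2-enal.

Assumption: positions are numbered as in the daucane skeleton (C1 methyl-bearing ring-fusion carbon, C4 isopropyl carbinol, C5 ring-fusion CH, C6 benzoate carbon, C8=C9 ring alkene, C10 angelate carbon); compounds 1, 4, 18, 21 and all reagents are bought.

**Route**

Step 1
Reactants: 1 ethyl (3R)-4-chloro-3-hydroxybutanoate
Product: 2 ethyl 2-[(2R)-oxiran-2-yl]acetate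
Conditions: Ag2O (0.6 equiv), 1,2-dimethoxyethane, 60 °C, dark
Reagents that add atoms: none
Why: Silver-assisted intramolecular Williamson closure gives the epoxide without the base that would open it to the 4-hydroxycrotonate, and the C–O stereocentre is not touched.

Step 2
Reactants: 2 ethyl 2-[(2R)-oxiran-2-yl]acetate
Product: 3 ethyl (3S)-3-hydroxy-5-methylhex-5-enoate
Conditions: CH2=C(CH3)MgBr (1.5 equiv), CuI (10 mol%), THF, −40 °C; then H2O/aq. NH4Cl
Reagents that add atoms: isopropenylmagnesium bromide CC(=C)[Mg]Br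
Why: Copper-catalysed SN2 opening of the epoxide at its terminal carbon outruns ester attack at −40 °C and leaves the carbinol centre intact (the descriptor changes only through priorities).

Step 3
Reactants: 4 (2E)-3-methyl-4-oxobut-2-en-1-yl acetate
Product: 6 (2E)-4,4-dimethoxy-3-methylbut-2-en-1-ol, via acetal acetate 5 (not isolated)
Conditions: HC(OMe)3, MeOH, pyridinium p-toluenesulfonate (cat.), 23 °C; then K2CO3 (0.3 equiv), MeOH, 23 °C
Reagents that add atoms: trimethyl orthoformate COC(OC)OC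
Why: Acid-catalysed acetalisation followed by base-catalysed methanolysis of the acetate gives the allylic alcohol with the E geometry unchanged.

Step 4
Reactants: 3 ethyl (3S)-3-hydroxy-5-methylhex-5-enoate; 6 (2E)-4,4-dimethoxy-3-methylbut-2-en-1-ol
Product: 7 (2E)-4,4-dimethoxy-3-methylbut-2-en-1-yl (3S)-3-hydroxy-5-methylhex-5-enoate
Conditions: 6 (1.5 equiv), ClBu2SnOSnBu2OH (5 mol%), toluene, reflux with removal of EtOH
Reagents that add atoms: none
Why: Neutral distannoxane-catalysed transesterification (Otera) exchanges ethanol for the primary allylic alcohol and tolerates the free β-hydroxyl and the acetal.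

Step 5
Reactants: 7 (2E)-4,4-dimethoxy-3-methylbut-2-en-1-yl (3S)-3-hydroxy-5-methylhex-5-enoate
Product: 9 methyl (2S,3S)-2-[(2S)-1,1-dimethoxy-2-methylbut-3-en-2-yl]-3-hydroxy-5-methylhex-5-enoate, via carboxylic acid 8 (not isolated)
Conditions: LiN(i-Pr)2 (2.3 equiv), THF, −78 °C, then 23 → 60 °C; cold 1 M HCl to pH 4 and extraction; crude 8 with Me3SiCHN2, toluene/MeOH, 0 °C
Reagents that add atoms: (trimethylsilyl)diazomethane C[Si](C)(C)C=[N+]=[N-]
Why: In this dianionic Ireland–Claisen [3,3]-sigmatropic rearrangement the lithium-chelated alkoxide–enolate has a fixed Z geometry and is attacked anti to the C7 chain (Fráter–Seebach sense) to set C5, while the chair transition state with the E-allyl unit puts CH(OMe)2 equatorial and so sets the quaternary C1.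

Step 6
Reactants: 9 methyl (2S,3S)-2-[(2S)-1,1-dimethoxy-2-methylbut-3-en-2-yl]-3-hydroxy-5-methylhex-5-enoate
Product: 10 methyl (2S,3S)-2-[(2S)-1,1-dimethoxy-2-methylbut-3-en-2-yl]-5-methyl-3-[(triethylsilyl)oxy]hex-5-enoate
Conditions: Et3SiCl, imidazole, DMF, 23 °C
Reagents that add atoms: chlorotriethylsilane CC[Si](Cl)(CC)CC
Why: Silylation masks the C6 hydroxyl so that the β-oxygenated aldehyde of the next two steps cannot dehydrate or undergo retro-aldol cleavage.

Step 7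
Reactants: 10 methyl (2S,3S)-2-[(2S)-1,1-dimethoxy-2-methylbut-3-en-2-yl]-5-methyl-3-[(triethylsilyl)oxy]hex-5-enoate
Product: 11 (2S,3S)-2-[(2S)-1,1-dimethoxy-2-methylbut-3-en-2-yl]-5-methyl-3-[(triethylsilyl)oxy]hex-5-enal
Conditions: i-Bu2AlH (1.1 equiv), CH2Cl2, −78 °C; aq. potassium sodium tartrate (KNaC4H4O6)
Reagents that add atoms: none
Why: Partial reduction of the hindered ester stops at the tetrahedral aluminate at −78 °C and releases the aldehyde on work-up without epimerising C5.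

Step 8
Reactants: 11 (2S,3S)-2-[(2S)-1,1-dimethoxy-2-methylbut-3-en-2-yl]-5-methyl-3-[(triethylsilyl)oxy]hex-5-enal
Product: 12 (2S,3S)-3-(dimethoxymethyl)-3-methyl-2-{(1S)-3-methyl-1-[(triethylsilyl)oxy]but-3-en-1-yl}cyclopentan-1-one
Conditions: [Rh(nbd)(dppe)]BF4 (5 mol%; nbd = norbornadiene, dppe = Ph2PCH2CH2PPh2), activated with H2 then purged with Ar, CH2Cl2, 23 °C
Reagents that add atoms: none
Why: Intramolecular hydroacylation of the 4-pentenal (acyl C–H insertion, alkene insertion, reductive elimination) closes the cyclopentanone, helped by the quaternary centre, while the 1,1-disubstituted alkene would need a slower six-membered closure and no stereocentre is touched.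

Step 9
Reactants: 12 (2S,3S)-3-(dimethoxymethyl)-3-methyl-2-{(1S)-3-methyl-1-[(triethylsilyl)oxy]but-3-en-1-yl}cyclopentan-1-one
Product: 13 (1R,2S,3S)-3-(dimethoxymethyl)-3-methyl-2-{(1S)-3-methyl-1-[(triethylsilyl)oxy]but-3-en-1-yl}-1-(propan-2-yl)cyclopentan-1-ol
Conditions: i-PrMgCl (2.0 equiv), LaCl3·2LiCl (30 mol%), THF, −20 → 0 °C; then H2O/aq. NH4Cl
Reagents that add atoms: isopropylmagnesium chloride CC(C)[Mg]Cl
Why: Lanthanum-promoted Grignard 1,2-addition suppresses enolisation and reduction, and the nucleophile enters the carbonyl face anti to the adjacent C5 side chain and the cis C1 methyl, so the C4 hydroxyl ends up cis to both.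

Step 10
Reactants: 13 (1R,2S,3S)-3-(dimethoxymethyl)-3-methyl-2-{(1S)-3-methyl-1-[(triethylsilyl)oxy]but-3-en-1-yl}-1-(propan-2-yl)cyclopentan-1-ol
Product: 14 (1S,2S,3R)-3-hydroxy-2-[(1S)-1-hydroxy-3-methylbut-3-en-1-yl]-1-methyl-3-(propan-2-yl)cyclopentane-1-carbaldehyde
Conditions: 0.5 M aq. HCl, THF, 0 → 23 °C
Reagents that add atoms: water O
Why: Mild acid hydrolysis removes the dimethyl acetal and the triethylsilyl ether together, and the non-enolisable aldehyde cannot form a lactol because C6 and C10 sit trans on the cyclopentane.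

Step 11
Reactants: 14 (1S,2S,3R)-3-hydroxy-2-[(1S)-1-hydroxy-3-methylbut-3-en-1-yl]-1-methyl-3-(propan-2-yl)cyclopentane-1-carbaldehyde
Product: 15 (1R,2S,3S)-2-[(1S)-1-hydroxy-3-methylbut-3-en-1-yl]-3-(1-hydroxyprop-2-en-1-yl)-3-methyl-1-(propan-2-yl)cyclopentan-1-ol (both epimers at the new carbinol)
Conditions: CH2=CHMgBr (4 equiv), THF, −78 → 0 °C; then H2O/aq. NH4Cl
Reagents that add atoms: vinylmagnesium bromide C=C[Mg]Br
Why: Grignard addition to the neopentyl aldehyde installs C9, and the new C10 centre need not be controlled because it is erased in step 13 and reset in step 15.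

Step 12
Reactants: 15 (1R,2S,3S)-2-[(1S)-1-hydroxy-3-methylbut-3-en-1-yl]-3-(1-hydroxyprop-2-en-1-yl)-3-methyl-1-(propan-2-yl)cyclopentan-1-ol
Product: 16 (3R,3aS,4S,8aS)-6,8a-dimethyl-3-(propan-2-yl)-1,2,3,3a,4,5,8,8a-octahydroazulene-3,4,8-triol (both C8 epimers)
Conditions: second-generation Grubbs catalyst (H2IMes)(PCy3)Cl2Ru=CHPh (5 mol%), CH2Cl2, 40 °C
Reagents that add atoms: none
Why: Ring-closing metathesis between the vinyl carbinol and the 1,1-disubstituted alkene, driven by loss of ethene, closes the trans-fused cycloheptene with the C8=C9 alkene in place.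

Step 13
Reactants: 16 (3R,3aS,4S,8aS)-6,8a-dimethyl-3-(propan-2-yl)-1,2,3,3a,4,5,8,8a-octahydroazulene-3,4,8-triol
Product: 17 (3R,3aS,4S,8aS)-3,4-dihydroxy-6,8a-dimethyl-3-(propan-2-yl)-2,3,3a,4,5,8a-hexahydroazulen-8(1H)-one
Conditions: MnO2 (activated, 20 equiv), CH2Cl2, 23 °C
Reagents that add atoms: none
Why: MnO2 oxidises only the allylic alcohol, so both C10 epimers converge on one enone while the secondary C6 and tertiary C4 hydroxyls stay.

Step 14
Reactants: 17 (3R,3aS,4S,8aS)-3,4-dihydroxy-6,8a-dimethyl-3-(propan-2-yl)-2,3,3a,4,5,8a-hexahydroazulen-8(1H)-one; 18 4-[(tert-butyldimethylsilyl)oxy]benzoic acid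
Product: 19 (3R,3aS,4S,8aS)-3-hydroxy-6,8a-dimethyl-8-oxo-3-(propan-2-yl)-1,2,3,3a,4,5,8,8a-octahydroazulen-4-yl 4-[(tert-butyldimethylsilyl)oxy]benzoate
Conditions: dicyclohexylcarbodiimide, 4-(dimethylamino)pyridine (cat.), CH2Cl2, 23 °C
Reagents that add atoms: none
Why: Steglich esterification acylates the only secondary hydroxyl (C6), the tertiary C4 hydroxyl being inert.

Step 15
Reactants: 19 (3R,3aS,4S,8aS)-3-hydroxy-6,8a-dimethyl-8-oxo-3-(propan-2-yl)-1,2,3,3a,4,5,8,8a-octahydroazulen-4-yl 4-[(tert-butyldimethylsilyl)oxy]benzoate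
Product: 20 (3R,3aS,4S,8S,8aS)-3,8-dihydroxy-6,8a-dimethyl-3-(propan-2-yl)-1,2,3,3a,4,5,8,8a-octahydroazulen-4-yl 4-[(tert-butyldimethylsilyl)oxy]benzoate
Conditions: NaBH4, CeCl3·7H2O, MeOH, −78 → −40 °C
Reagents that add atoms: none
Why: Luche 1,2-reduction delivers hydride to the enone face opposite the adjacent angular methyl, which places the C10 hydroxyl cis to that methyl (10S) and leaves the benzoate alone.

Step 16
Reactants: 20 (3R,3aS,4S,8S,8aS)-3,8-dihydroxy-6,8a-dimethyl-3-(propan-2-yl)-1,2,3,3a,4,5,8,8a-octahydroazulen-4-yl 4-[(tert-butyldimethylsilyl)oxy]benzoate; 21 (2Z)-2-methylbut-2-enoic acid (angelic acid)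
Product: 24 (3R,3aS,4S,8S,8aS)-3-hydroxy-6,8a-dimethyl-8-{[(2Z)-2-methylbut-2-enoyl]oxy}-3-(propan-2-yl)-1,2,3,3a,4,5,8,8a-octahydroazulen-4-yl 4-hydroxybenzoate, via mixed anhydride 22 (not isolated), via silyl ether 23 (not isolated)
Conditions: 21 (3 equiv), 2,4,6-Cl3C6H2COCl, Et3N, toluene, 23 °C; add 20, 80 °C; cool, MeOH quench of excess anhydride; then Bu4NF/AcOH (1:1), THF, 0 °C
Reagents that add atoms: none
Why: Yamaguchi esterification through the preformed mixed anhydride, run without a nucleophilic catalyst, acylates the hindered allylic C10 hydroxyl without Z-to-E isomerisation, and buffered fluoride then cleaves only the aryl silyl ether.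

**Compound list**
1 | ethyl (3R)-4-chloro-3-hydroxybutanoate | CCOC(=O)C[C@@H](O)CCl | starting material
2 | ethyl 2-[(2R)-oxiran-2-yl]acetate | CCOC(=O)C[C@@H]1CO1 | intermediate
3 | ethyl (3S)-3-hydroxy-5-methylhex-5-enoate | CCOC(=O)C[C@@H](O)CC(C)=C | intermediate
4 | (2E)-3-methyl-4-oxobut-2-en-1-yl acetate [(E)-4-acetoxy-2-methylbut-2-enal] | CC(=O)OC/C=C(\C)C=O | starting material
5 | (2E)-4,4-dimethoxy-3-methylbut-2-en-1-yl acetate | CC(=O)OC/C=C(\C)C(OC)OC | intermediate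
6 | (2E)-4,4-dimethoxy-3-methylbut-2-en-1-ol | OC/C=C(\C)C(OC)OC | intermediate
7 | (2E)-4,4-dimethoxy-3-methylbut-2-en-1-yl (3S)-3-hydroxy-5-methylhex-5-enoate | COC(OC)/C(C)=C/COC(=O)C[C@@H](O)CC(C)=C | intermediate
8 | (2S,3S)-2-[(2S)-1,1-dimethoxy-2-methylbut-3-en-2-yl]-3-hydroxy-5-methylhex-5-enoic acid | OC(=O)[C@H]([C@@H](O)CC(C)=C)[C@](C)(C=C)C(OC)OC | intermediate
9 | methyl (2S,3S)-2-[(2S)-1,1-dimethoxy-2-methylbut-3-en-2-yl]-3-hydroxy-5-methylhex-5-enoate | COC(=O)[C@H]([C@@H](O)CC(C)=C)[C@](C)(C=C)C(OC)OC | intermediate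
10 | methyl (2S,3S)-2-[(2S)-1,1-dimethoxy-2-methylbut-3-en-2-yl]-5-methyl-3-[(triethylsilyl)oxy]hex-5-enoate | COC(=O)[C@H]([C@@H](O[Si](CC)(CC)CC)CC(C)=C)[C@](C)(C=C)C(OC)OC | intermediate
11 | (2S,3S)-2-[(2S)-1,1-dimethoxy-2-methylbut-3-en-2-yl]-5-methyl-3-[(triethylsilyl)oxy]hex-5-enal | O=C[C@H]([C@@H](O[Si](CC)(CC)CC)CC(C)=C)[C@](C)(C=C)C(OC)OC | intermediate
12 | (2S,3S)-3-(dimethoxymethyl)-3-methyl-2-{(1S)-3-methyl-1-[(triethylsilyl)oxy]but-3-en-1-yl}cyclopentan-1-one | O=C1CC[C@](C)(C(OC)OC)[C@H]1[C@@H](O[Si](CC)(CC)CC)CC(C)=C | intermediate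
13 | (1R,2S,3S)-3-(dimethoxymethyl)-3-methyl-2-{(1S)-3-methyl-1-[(triethylsilyl)oxy]but-3-en-1-yl}-1-(propan-2-yl)cyclopentan-1-ol | CC(C)[C@]1(O)CC[C@](C)(C(OC)OC)[C@H]1[C@@H](O[Si](CC)(CC)CC)CC(C)=C | intermediate
14 | (1S,2S,3R)-3-hydroxy-2-[(1S)-1-hydroxy-3-methylbut-3-en-1-yl]-1-methyl-3-(propan-2-yl)cyclopentane-1-carbaldehyde | CC(C)[C@]1(O)CC[C@](C)(C=O)[C@H]1[C@@H](O)CC(C)=C | intermediate
15 | (1R,2S,3S)-2-[(1S)-1-hydroxy-3-methylbut-3-en-1-yl]-3-(1-hydroxyprop-2-en-1-yl)-3-methyl-1-(propan-2-yl)cyclopentan-1-ol (both epimers at the vinyl carbinol) | CC(C)[C@]1(O)CC[C@](C)(C(O)C=C)[C@H]1[C@@H](O)CC(C)=C | intermediate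
16 | (3R,3aS,4S,8aS)-6,8a-dimethyl-3-(propan-2-yl)-1,2,3,3a,4,5,8,8a-octahydroazulene-3,4,8-triol (both C8 epimers) | OC1C=C(C)C[C@H](O)[C@@H]2[C@]1(C)CC[C@@]2(O)C(C)C | intermediate
17 | (3R,3aS,4S,8aS)-3,4-dihydroxy-6,8a-dimethyl-3-(propan-2-yl)-2,3,3a,4,5,8a-hexahydroazulen-8(1H)-one | O=C1C=C(C)C[C@H](O)[C@@H]2[C@]1(C)CC[C@@]2(O)C(C)C | intermediate
18 | 4-[(tert-butyldimethylsilyl)oxy]benzoic acid | O=C(O)c1ccc(O[Si](C)(C)C(C)(C)C)cc1 | starting material
19 | (3R,3aS,4S,8aS)-3-hydroxy-6,8a-dimethyl-8-oxo-3-(propan-2-yl)-1,2,3,3a,4,5,8,8a-octahydroazulen-4-yl 4-[(tert-butyldimethylsilyl)oxy]benzoate | O=C1C=C(C)C[C@H](OC(=O)c3ccc(O[Si](C)(C)C(C)(C)C)cc3)[C@@H]2[C@]1(C)CC[C@@]2(O)C(C)C | intermediate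
20 | (3R,3aS,4S,8S,8aS)-3,8-dihydroxy-6,8a-dimethyl-3-(propan-2-yl)-1,2,3,3a,4,5,8,8a-octahydroazulen-4-yl 4-[(tert-butyldimethylsilyl)oxy]benzoate | O[C@H]1C=C(C)C[C@H](OC(=O)c3ccc(O[Si](C)(C)C(C)(C)C)cc3)[C@@H]2[C@]1(C)CC[C@@]2(O)C(C)C | intermediate
21 | (2Z)-2-methylbut-2-enoic acid (angelic acid) | C/C=C(/C)C(=O)O | starting material
22 | (2Z)-2-methylbut-2-enoic 2,4,6-trichlorobenzoic anhydride | C/C=C(/C)C(=O)OC(=O)c1c(Cl)cc(Cl)cc1Cl | intermediate
23 | (3R,3aS,4S,8S,8aS)-3-hydroxy-6,8a-dimethyl-8-{[(2Z)-2-methylbut-2-enoyl]oxy}-3-(propan-2-yl)-1,2,3,3a,4,5,8,8a-octahydroazulen-4-yl 4-[(tert-butyldimethylsilyl)oxy]benzoate | C/C=C(/C)C(=O)O[C@H]1C=C(C)C[C@H](OC(=O)c3ccc(O[Si](C)(C)C(C)(C)C)cc3)[C@@H]2[C@]1(C)CC[C@@]2(O)C(C)C | intermediate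
24 | (3R,3aS,4S,8S,8aS)-3-hydroxy-6,8a-dimethyl-8-{[(2Z)-2-methylbut-2-enoyl]oxy}-3-(propan-2-yl)-1,2,3,3a,4,5,8,8a-octahydroazulen-4-yl 4-hydroxybenzoate | C/C=C(/C)C(=O)O[C@H]1C=C(C)C[C@H](OC(=O)c2ccc(O)cc2)[C@@H]2[C@]1(C)CC[C@@]2(O)C(C)C | target

**Step count**
Total: 16 steps. Longest linear sequence: 15 steps (1 → 2 → 3 → 7 → 9 → 10 → 11 → 12 → 13 → 14 → 15 → 16 → 17 → 19 → 20 → 24); step 3 is the side branch.

**Steps most likely to fail, with fallbacks**

Step 5 (dianionic Claisen). The lithium dianion must survive warming long enough to form a quaternary carbon, and the facial control rests on one chelate. The fallback sets out from 7 and comes back at 10. Compound 7 is silylated first (Et3SiCl, imidazole) to the allyl ester silyl ether F1. Enolisation with LiN(i-Pr)2 in THF/DMPU and trapping with Me3SiCl gives the Z-configured silyl ketene acetal F2. This rearranges at 60 °C through the same chair to the trimethylsilyl ester F3, and mild aqueous work-up gives the silyloxy acid F4. Me3SiCHN2 then gives 10, so step 6 is skipped. Enolate geometry now comes from the polar cosolvent and the facial bias from the inside-alkoxy conformer of the C6 stereocentre instead of a chelate. The same anti sense is expected but with a lower ratio; minor isomers would be removed at the cyclic ketone 12.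

Step 8 (hydroacylation). The aldehyde is α-branched and congested, and decarbonylation can kill the catalyst. The fallback sets out from 11 and comes back at 12. Vinylmagnesium bromide adds to 11 to give the allylic alcohol F5 (both epimers). Dess–Martin periodinane gives the vinyl ketone F6. The second-generation Grubbs catalyst closes the five-membered ring between the two monosubstituted alkenes to the cyclopentenone F7, the 1,1-disubstituted alkene staying out. Conjugate reduction with the Stryker reagent [(Ph3P)CuH]6 gives 12.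

Step 16 (angelate on the hindered C10 hydroxyl). Acylation next to the quaternary carbon is slow, and forcing it risks isomerisation to the tiglate. The fallback sets out from 20 and comes back at 23. Compound 20 is esterified (dicyclohexylcarbodiimide, 4-(dimethylamino)pyridine) with the less hindered 2-[bis(2,2,2-trifluoroethoxy)phosphoryl]propanoic acid to the phosphonate ester F8. A Still–Gennari olefination with acetaldehyde (KN(SiMe3)2, 18-crown-6, THF, −78 °C) then builds the Z-alkene on the molecule and gives 23. Bu4NF/AcOH gives 24.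

**Further compounds**
F1 | step 5 | (2E)-4,4-dimethoxy-3-methylbut-2-en-1-yl (3S)-5-methyl-3-[(triethylsilyl)oxy]hex-5-enoate | COC(OC)/C(C)=C/COC(=O)C[C@@H](O[Si](CC)(CC)CC)CC(C)=C
F2 | step 5 | (1Z,3S)-1-{[(2E)-4,4-dimethoxy-3-methylbut-2-en-1-yl]oxy}-5-methyl-3-[(triethylsilyl)oxy]-1-[(trimethylsilyl)oxy]hexa-1,5-diene (silyl ketene acetal) | C[Si](C)(C)O/C(OC/C=C(\C)C(OC)OC)=C\[C@@H](O[Si](CC)(CC)CC)CC(C)=C
F3 | step 5 | trimethylsilyl (2S,3S)-2-[(2S)-1,1-dimethoxy-2-methylbut-3-en-2-yl]-5-methyl-3-[(triethylsilyl)oxy]hex-5-enoate | C[Si](C)(C)OC(=O)[C@H]([C@@H](O[Si](CC)(CC)CC)CC(C)=C)[C@](C)(C=C)C(OC)OC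
F4 | step 5 | (2S,3S)-2-[(2S)-1,1-dimethoxy-2-methylbut-3-en-2-yl]-5-methyl-3-[(triethylsilyl)oxy]hex-5-enoic acid | OC(=O)[C@H]([C@@H](O[Si](CC)(CC)CC)CC(C)=C)[C@](C)(C=C)C(OC)OC
F5 | step 8 | (5S)-4-[(2S)-1,1-dimethoxy-2-methylbut-3-en-2-yl]-7-methyl-5-[(triethylsilyl)oxy]octa-1,7-dien-3-ol (C4 configured as in 11; both C3 epimers) | C=CC(O)[C@H]([C@@H](O[Si](CC)(CC)CC)CC(C)=C)[C@](C)(C=C)C(OC)OC
F6 | step 8 | (4S,5S)-4-[(2S)-1,1-dimethoxy-2-methylbut-3-en-2-yl]-7-methyl-5-[(triethylsilyl)oxy]octa-1,7-dien-3-one | C=CC(=O)[C@H]([C@@H](O[Si](CC)(CC)CC)CC(C)=C)[C@](C)(C=C)C(OC)OC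
F7 | step 8 | (4S,5S)-4-(dimethoxymethyl)-4-methyl-5-{(1S)-3-methyl-1-[(triethylsilyl)oxy]but-3-en-1-yl}cyclopent-2-en-1-one | O=C1C=C[C@](C)(C(OC)OC)[C@H]1[C@@H](O[Si](CC)(CC)CC)CC(C)=C
F8 | step 16 | (3R,3aS,4S,8S,8aS)-8-({2-[bis(2,2,2-trifluoroethoxy)phosphoryl]propanoyl}oxy)-3-hydroxy-6,8a-dimethyl-3-(propan-2-yl)-1,2,3,3a,4,5,8,8a-octahydroazulen-4-yl 4-[(tert-butyldimethylsilyl)oxy]benzoate (both epimers at the phosphonate carbon) | CC(P(=O)(OCC(F)(F)F)OCC(F)(F)F)C(=O)O[C@H]1C=C(C)C[C@H](OC(=O)c3ccc(O[Si](C)(C)C(C)(C)C)cc3)[C@@H]2[C@]1(C)CC[C@@]2(O)C(C)C
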